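**Plan**
1. Retrosynthesis: the diene side chain is cut at C13–C14 (vinyl coupling) and C12=C13 (iodo-olefination) and shortened at C11–C12; the oxygens at C6, C7 and C8 are traced back to a C6 silyl enol ether.
2. Both rings are then opened in one cut at C5–C10 and C8–C9: C6 with its oxygen is C2 of a diene C5=C6–C7=C8, C11 on C9 is the formyl group that activates a C9=C10 dienophile, and C1–C4 of ring A is the tether between them.
3. The acyclic trienal is cut at C4–C5, which leads to methyl geranate (C1–C4, C9–C11, C18–C20, with the (E)-alkene already in place) and pent-3-en-2-one (C5–C8, C17).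
4. Forward: the chain is joined at C4–C5, rings A and B close together in the intramolecular Diels–Alder step, then C12 is added, ring B is oxygenated and the side chain is completed.
5. Stereochemistry: C10 from a chiral boron Lewis acid; C5 and C9 from the endo transition state of the (E)-enal; C8, C6 and C7 from reagent attack on the face of ring B anti to C20 (epoxidation, dihydroxylation, hydride); 12Z from the Stork–Zhao olefination.

Key step: step 7

Remark on numbering: labdane numbering is used for all cyclic compounds (ring A = C1–C5 and C10, ring B = C5–C10, C11 and C12 on C9, C17 on C8, C18 and C19 on C4, C20 on C10); "syn" and "anti" refer to the face of ring B that carries C20.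
Assumption: the enal is taken to bind the boron catalyst in the usual formyl C–H···O, s-trans mode, for which the (S)-configured catalyst leaves the Si face of C10 open and should give 10R; if the sense proved opposite, the mirror-image catalyst would be used.

**Step 1**
Reactants: 1 (3E)-pent-3-en-2-one
Product: 2 (3E)-2-(trimethylsilyloxy)penta-1,3-diene
Conditions: Me3SiOTf, Et3N, Et2O, 0 °C
Reagents that add atoms: trimethylsilyl trifluoromethanesulfonate, C[Si](C)(C)OS(=O)(=O)C(F)(F)F
Why: Soft enolisation of the enone by a silyl triflate and a tertiary amine removes a proton from the α'-methyl group and should give the cross-conjugated 2-silyloxy diene, whose terminal CH2 is the nucleophile of step 3.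

**Step 2**
Reactants: 3 methyl (2E)-3,7-dimethylocta-2,6-dienoate (methyl geranate)
Product: 4 methyl (2E)-7-chloro-3,7-dimethyloct-2-enoate
Conditions: HCl (g), CH2Cl2, −30 → 0 °C
Reagents that add atoms: hydrogen chloride, Cl
Why: Markovnikov hydrochlorination takes place at the electron-rich isopropylidene alkene and should leave the electron-poor conjugated C2=C3 bond and its (E)-geometry untouched.

**Step 3**
Reactants: 4 methyl (2E)-7-chloro-3,7-dimethyloct-2-enoate; 2 (3E)-2-(trimethylsilyloxy)penta-1,3-diene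
Product: 5 methyl (2E,10E)-3,7,7-trimethyl-9-oxododeca-2,10-dienoate
Conditions: TiCl4 (1.2 equiv), CH2Cl2, −78 → −45 °C, 2 added slowly; aq. NaHCO3
Reagents that add atoms: none
Why: TiCl4 ionises the tertiary chloride and the cation is trapped at the CH2 terminus of the silyl dienol ether (Lewis-acid-mediated α-tert-alkylation of a silyl enol ether, an SN1-type Mukaiyama alkylation), which forms the C4–C5 bond and the quaternary carbon C4, the deactivated enoate alkene being too poor a π-nucleophile to intercept the cation at low temperature.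

**Step 4**
Reactants: 5 methyl (2E,10E)-3,7,7-trimethyl-9-oxododeca-2,10-dienoate
Product: 6 methyl (2E,8Z,10E)-3,7,7-trimethyl-9-[(triisopropylsilyl)oxy]dodeca-2,8,10-trienoate
Conditions: i-Pr3SiOTf, Et3N, CH2Cl2, −78 → 0 °C
Reagents that add atoms: triisopropylsilyl trifluoromethanesulfonate, CC(C)[Si](C(C)C)(C(C)C)OS(=O)(=O)C(F)(F)F
Why: Soft enolisation at the α'-methylene C5 is expected to give the thermodynamically preferred (Z)-silyl enol ether, in which the bulky C4 residue is anti to the propenyl group so that the diene C5=C6–C7=C8 can reach the s-cis form with both terminal substituents outside, and the triisopropylsilyl group is chosen for its stability toward the acidic catalyst of step 7.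

**Step 5**
Reactants: 6 methyl (2E,8Z,10E)-3,7,7-trimethyl-9-[(triisopropylsilyl)oxy]dodeca-2,8,10-trienoate
Product: 7 (2E,8Z,10E)-3,7,7-trimethyl-9-[(triisopropylsilyl)oxy]dodeca-2,8,10-trien-1-ol
Conditions: i-Bu2AlH, CH2Cl2, −78 °C; aqueous potassium sodium tartrate
Reagents that add atoms: none
Why: Hydride reduction of the conjugated ester in the 1,2-sense gives the allylic alcohol and does not touch the silyl enol ether.

**Step 6**
Reactants: 7 (2E,8Z,10E)-3,7,7-trimethyl-9-[(triisopropylsilyl)oxy]dodeca-2,8,10-trien-1-ol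
Product: 8 (2E,8Z,10E)-3,7,7-trimethyl-9-[(triisopropylsilyl)oxy]dodeca-2,8,10-trienal
Conditions: MnO2, CH2Cl2, rt
Reagents that add atoms: none
Why: Allylic oxidation with MnO2 is neutral and should preserve both the (2E)-geometry and the acid-labile silyl dienol ether.

**Step 7**
Reactants: 8 (2E,8Z,10E)-3,7,7-trimethyl-9-[(triisopropylsilyl)oxy]dodeca-2,8,10-trienal
Product: 9 (5R,8R,9R,10R)-6-[(triisopropylsilyl)oxy]-12,13,14,15,16-pentanorlabd-6-en-11-al
Conditions: (S)-3,3-diphenyl-1-(2-methylphenyl)tetrahydro-1H,3H-pyrrolo[1,2-c][1,3,2]oxazaborole (20 mol %), (CF3SO2)2NH (18 mol %), CH2Cl2, −78 → −40 °C; Et3N quench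
Reagents that add atoms: none
Why: Proposed new method: the N-protonated oxazaborolidine binds the formyl oxygen and lowers the LUMO of the C9=C10 dienophile, so that the nucleophilic terminus C5 of the 2-silyloxy diene adds to the β-carbon C10 while the C8–C9 bond forms later in the same concerted, asynchronous [4+2] event; the closest known reaction type is the enantioselective Diels–Alder reaction of enals with 2-silyloxy dienes under cationic oxazaborolidine catalysis, including its intramolecular form with 2,8,10-trienals, which has not been shown for a β,β-disubstituted enal that must create a quaternary carbon. Ring B closes as the cyclohexene of the cycloaddition (bonds C5–C10 and C8–C9), and ring A closes in the same event as a six-membered ring through the four-carbon tether C1–C4, whose chair-like fold is favoured by the gem-dimethyl group at C4. C10 is set by the catalyst, whose aryl group covers the Re face of C10 so that C5 adds to the Si face; C5 follows from the endo transition state (formyl group under the diene), which with an (E)-dienophile gives the trans ring fusion; C9 follows from suprafacial addition to the (E)-enal, which keeps C11 cis to C20; C8 follows from the (E)-propenyl terminus and becomes planar again in step 11. The step needs enantioface and endo selectivity: the first rests on the catalyst, the second on Lewis-acid activation and on the defined (2E) and (8Z,10E) geometries of the substrate, and both C9 (α to the formyl group) and C5 (α to the later C6 ketone) can in any case equilibrate to the trans-fused, equatorial arrangement. Regiochemistry is not in question, because the tether allows only this mode and the silyloxy group at C6 polarises the diene in the matched sense.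

**Step 8**
Reactants: 9 (5R,8R,9R,10R)-6-[(triisopropylsilyl)oxy]-12,13,14,15,16-pentanorlabd-6-en-11-al
Product: 10 (5R,8S,9R,10S)-6-[(triisopropylsilyl)oxy]-13,14,15,16-tetranorlabda-6,11-diene
Conditions: Ph3PCH3Br, KN(SiMe3)2, THF, 0 °C; then 9, −78 → 0 °C
Reagents that add atoms: methyltriphenylphosphonium bromide, C[P+](c1ccccc1)(c1ccccc1)c1ccccc1.[Br-]
Why: Wittig methylenation at low temperature converts the hindered aldehyde into the C11=C12 vinyl group fast enough that the α-stereocentre C9 should not epimerise, and the silyl enol ether is stable to the base.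

**Step 9**
Reactants: 10 (5R,8S,9R,10S)-6-[(triisopropylsilyl)oxy]-13,14,15,16-tetranorlabda-6,11-diene
Product: 12 (5R,8S,9R,10S)-6-[(triisopropylsilyl)oxy]-13,14,15,16-tetranorlabd-6-en-12-ol, via B-alkyl-9-BBN adduct 11 (not isolated)
Conditions: 9-borabicyclo[3.3.1]nonane (9-BBN), THF, 0 °C → rt; then aq. NaOH, H2O2, 0 °C
Reagents that add atoms: hydrogen peroxide, OO
Why: Hydroboration–oxidation with the bulky borane is anti-Markovnikov and selective for the monosubstituted alkene over the hindered trisubstituted silyl enol ether, and should give the C12 alcohol.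

**Step 10**
Reactants: 12 (5R,8S,9R,10S)-6-[(triisopropylsilyl)oxy]-13,14,15,16-tetranorlabd-6-en-12-ol
Product: 13 (5R,8S,9R,10S)-12-[(triethylsilyl)oxy]-6-[(triisopropylsilyl)oxy]-13,14,15,16-tetranorlabd-6-ene
Conditions: Et3SiCl, imidazole, CH2Cl2, 0 °C
Reagents that add atoms: chlorotriethylsilane, CC[Si](Cl)(CC)CC
Why: Silylation of the primary alcohol (standard protection) masks it against intramolecular conjugate addition to the enone formed in the next step.

**Step 11**
Reactants: 13 (5R,8S,9R,10S)-12-[(triethylsilyl)oxy]-6-[(triisopropylsilyl)oxy]-13,14,15,16-tetranorlabd-6-ene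
Product: 14 (5R,9R,10S)-12-[(triethylsilyl)oxy]-13,14,15,16-tetranorlabd-7-en-6-one
Conditions: Pd(OAc)2 (1.2 equiv), MeCN, 40 °C
Reagents that add atoms: none
Why: Saegusa–Ito oxidation, in which the silyl enol ether is converted into a palladium enolate at C7 and β-hydride elimination of H-8, the only β-hydrogen available, should give the 7-en-6-one and make C8 planar.

**Step 12**
Reactants: 14 (5R,9R,10S)-12-[(triethylsilyl)oxy]-13,14,15,16-tetranorlabd-7-en-6-one
Product: 15 (5R,7R,8R,9S,10S)-7,8-epoxy-12-[(triethylsilyl)oxy]-13,14,15,16-tetranorlabdan-6-one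
Conditions: t-BuOOH, benzyltrimethylammonium hydroxide (cat.), THF, 0 °C → rt
Reagents that add atoms: tert-butyl hydroperoxide, CC(C)(C)OO
Why: Nucleophilic (Weitz–Scheffer) epoxidation, in which the peroxide anion adds to C8 from the face anti to C20 because the other face is screened by the syn-axial angular methyl group, sets C8 (oxygen anti to C20, C17 syn) and C7.

**Step 13**
Reactants: 15 (5R,7R,8R,9S,10S)-7,8-epoxy-12-[(triethylsilyl)oxy]-13,14,15,16-tetranorlabdan-6-one
Product: 17 (5R,8S,9S,10R)-12-[(triethylsilyl)oxy]-13,14,15,16-tetranorlabd-6-en-8-ol, via epoxy hydrazone 16 (not isolated)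
Conditions: N2H4·H2O, AcOH (cat.), i-PrOH, 0 °C → rt
Reagents that add atoms: none
Why: Wharton transposition, in which the epoxy hydrazone opens to an alkenyl diazene that loses N2, should give the C6=C7 alkene and the tertiary C8 alcohol, whose C–O bond is never broken so that the spatial arrangement at C8 is kept.

**Step 14**
Reactants: 17 (5R,8S,9S,10R)-12-[(triethylsilyl)oxy]-13,14,15,16-tetranorlabd-6-en-8-ol
Product: 18 (5R,8S,9S,10R)-8,12-bis[(triethylsilyl)oxy]-13,14,15,16-tetranorlabd-6-ene
Conditions: Et3SiOTf, 2,6-lutidine, CH2Cl2, −78 → 0 °C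
Reagents that add atoms: triethylsilyl trifluoromethanesulfonate, CC[Si](CC)(CC)OS(=O)(=O)C(F)(F)F
Why: Silylation of the tertiary allylic alcohol with a silyl triflate (standard protection) prevents later lactol formation with the C12 aldehyde and acyl migration to O8.

**Step 15**
Reactants: 18 (5R,8S,9S,10R)-8,12-bis[(triethylsilyl)oxy]-13,14,15,16-tetranorlabd-6-ene
Product: 19 (5R,6S,7S,8R,9S,10R)-8,12-bis[(triethylsilyl)oxy]-13,14,15,16-tetranorlabdane-6,7-diol
Conditions: OsO4 (5 mol %), N-methylmorpholine N-oxide, acetone/H2O, rt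
Reagents that add atoms: osmium tetroxide, O=[Os](=O)(=O)=O; N-methylmorpholine N-oxide, C[N+]1([O-])CCOCC1
Why: Catalytic cis-dihydroxylation should occur on the face anti to C20 because C17, C19 and C20 shield the other face, which sets C6 in its final configuration and places the C7 hydroxyl axial for the inversion that follows.

**Step 16**
Reactants: 19 (5R,6S,7S,8R,9S,10R)-8,12-bis[(triethylsilyl)oxy]-13,14,15,16-tetranorlabdane-6,7-diol
Product: 21 (5R,6S,8R,9S,10R)-6-hydroxy-8,12-bis[(triethylsilyl)oxy]-13,14,15,16-tetranorlabdan-7-one, via 6,7-O-dibutylstannylene acetal 20 (not isolated)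
Conditions: Bu2SnO, toluene, reflux with removal of water; then N-bromosuccinimide, CHCl3, rt
Reagents that add atoms: none
Why: Stannylene-mediated oxidation (brominolysis of a dibutylstannylene acetal) is known to oxidise the axial hydroxyl of a cis-1,2-diol, here the one at C7, and leaves C6 with its equatorial hydroxyl untouched.

**Step 17**
Reactants: 21 (5R,6S,8R,9S,10R)-6-hydroxy-8,12-bis[(triethylsilyl)oxy]-13,14,15,16-tetranorlabdan-7-one
Product: 22 (5R,6S,7R,8R,9S,10R)-8,12-bis[(triethylsilyl)oxy]-13,14,15,16-tetranorlabdane-6,7-diol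
Conditions: NaBH4, EtOH, −20 °C
Reagents that add atoms: none
Why: Borohydride reduction delivers hydride along the axial trajectory from the face anti to C20, the equatorial approach being blocked by the axial C17 methyl group, so that the new C7 hydroxyl is equatorial, syn to C20 and trans to the C6 hydroxyl.

**Step 18**
Reactants: 22 (5R,6S,7R,8R,9S,10R)-8,12-bis[(triethylsilyl)oxy]-13,14,15,16-tetranorlabdane-6,7-diol
Product: 23 (5R,6S,7R,8R,9S,10R)-8,12-bis[(triethylsilyl)oxy]-13,14,15,16-tetranorlabdane-6,7-diyl diacetate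
Conditions: Ac2O, pyridine, 4-(dimethylamino)pyridine (cat.), CH2Cl2, rt
Reagents that add atoms: acetic anhydride, CC(=O)OC(C)=O
Why: Acetylation under nucleophilic catalysis esterifies the two secondary hydroxyls, the only free hydroxyl groups in the molecule.

**Step 19**
Reactants: 23 (5R,6S,7R,8R,9S,10R)-8,12-bis[(triethylsilyl)oxy]-13,14,15,16-tetranorlabdane-6,7-diyl diacetate
Product: 25 (5R,6S,7R,8R,9S,10R)-12-oxo-8-[(triethylsilyl)oxy]-13,14,15,16-tetranorlabdane-6,7-diyl diacetate, via alkoxydimethylsulfonium chloride 24 (not isolated)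
Conditions: (COCl)2, DMSO, CH2Cl2, −78 → −30 °C; Et3N, −78 °C → rt
Reagents that add atoms: none
Why: Under Swern conditions a primary triethylsilyl ether is cleaved by the chlorosulfonium salt and oxidised directly to the aldehyde, while the hindered tertiary silyl ether and the acetates are not affected.

**Step 20**
Reactants: 25 (5R,6S,7R,8R,9S,10R)-12-oxo-8-[(triethylsilyl)oxy]-13,14,15,16-tetranorlabdane-6,7-diyl diacetate
Product: 26 (5R,6S,7R,8R,9S,10R,12Z)-13-iodo-8-[(triethylsilyl)oxy]-14,15-dinorlabd-12-ene-6,7-diyl diacetate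
Conditions: Ph3PEtI, n-BuLi, THF, rt; I2, −78 °C; NaN(SiMe3)2, −78 → −20 °C; then 25, −78 °C
Reagents that add atoms: ethyltriphenylphosphonium iodide, CC[P+](c1ccccc1)(c1ccccc1)c1ccccc1.[I-]; iodine, II
Why: Stork–Zhao olefination, in which the non-stabilised α-iodo ylide reacts under kinetic control through the cis-oxaphosphetane, should give the (Z)-vinyl iodide with iodine cis to C11.

**Step 21**
Reactants: 26 (5R,6S,7R,8R,9S,10R,12Z)-13-iodo-8-[(triethylsilyl)oxy]-14,15-dinorlabd-12-ene-6,7-diyl diacetate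
Product: 27 (5R,6S,7R,8R,9S,10R,12Z)-8-[(triethylsilyl)oxy]labda-12,14-diene-6,7-diyl diacetate
Conditions: Bu3SnCH=CH2, Pd(PPh3)4 (5 mol %), CuI (10 mol %), DMF, rt
Reagents that add atoms: tributyl(vinyl)stannane, C=C[Sn](CCCC)(CCCC)CCCC
Why: Stille coupling proceeds with retention of the alkene geometry, so that vinyl takes the place of iodine and the (12Z)-diene should result under neutral conditions at room temperature.

**Step 22**
Reactants: 27 (5R,6S,7R,8R,9S,10R,12Z)-8-[(triethylsilyl)oxy]labda-12,14-diene-6,7-diyl diacetate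
Product: 28 (5R,6S,7R,8R,9S,10R,12Z)-8-hydroxylabda-12,14-diene-6,7-diyl diacetate
Conditions: HF·pyridine, pyridine, THF, 0 °C → rt
Reagents that add atoms: none
Why: Fluoride-mediated desilylation frees the tertiary alcohol, and the buffered reagent is mild enough for the acetates and the diene.

**Compound list**
1 | (3E)-pent-3-en-2-one | C/C=C/C(C)=O | starting material
2 | (3E)-2-(trimethylsilyloxy)penta-1,3-diene | C=C(O[Si](C)(C)C)/C=C/C | intermediate
3 | methyl (2E)-3,7-dimethylocta-2,6-dienoate (methyl geranate) | COC(=O)/C=C(\C)CCC=C(C)C | starting material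
4 | methyl (2E)-7-chloro-3,7-dimethyloct-2-enoate | COC(=O)/C=C(\C)CCCC(C)(C)Cl | intermediate
5 | methyl (2E,10E)-3,7,7-trimethyl-9-oxododeca-2,10-dienoate | COC(=O)/C=C(\C)CCCC(C)(C)CC(=O)/C=C/C | intermediate
6 | methyl (2E,8Z,10E)-3,7,7-trimethyl-9-[(triisopropylsilyl)oxy]dodeca-2,8,10-trienoate | COC(=O)/C=C(\C)CCCC(C)(C)/C=C(O[Si](C(C)C)(C(C)C)C(C)C)/C=C/C | intermediate
7 | (2E,8Z,10E)-3,7,7-trimethyl-9-[(triisopropylsilyl)oxy]dodeca-2,8,10-trien-1-ol | OC/C=C(\C)CCCC(C)(C)/C=C(O[Si](C(C)C)(C(C)C)C(C)C)/C=C/C | intermediate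
8 | (2E,8Z,10E)-3,7,7-trimethyl-9-[(triisopropylsilyl)oxy]dodeca-2,8,10-trienal (Diels–Alder precursor) | O=C/C=C(\C)CCCC(C)(C)/C=C(O[Si](C(C)C)(C(C)C)C(C)C)/C=C/C | intermediate
9 | (5R,8R,9R,10R)-6-[(triisopropylsilyl)oxy]-12,13,14,15,16-pentanorlabd-6-en-11-al (trans-fused; CHO and C17 syn to C20) | O=C[C@@H]1[C@H](C)C=C(O[Si](C(C)C)(C(C)C)C(C)C)[C@@H]2C(C)(C)CCC[C@]21C | intermediate
10 | (5R,8S,9R,10S)-6-[(triisopropylsilyl)oxy]-13,14,15,16-tetranorlabda-6,11-diene | C=C[C@@H]1[C@H](C)C=C(O[Si](C(C)C)(C(C)C)C(C)C)[C@@H]2C(C)(C)CCC[C@]21C | intermediate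
11 | B-alkyl-9-BBN adduct of 10 (boron on C12) | B3(C4CCCC3CCC4)CC[C@@H]1[C@H](C)C=C(O[Si](C(C)C)(C(C)C)C(C)C)[C@@H]2C(C)(C)CCC[C@]21C | intermediate (not isolated)
12 | (5R,8S,9R,10S)-6-[(triisopropylsilyl)oxy]-13,14,15,16-tetranorlabd-6-en-12-ol | OCC[C@@H]1[C@H](C)C=C(O[Si](C(C)C)(C(C)C)C(C)C)[C@@H]2C(C)(C)CCC[C@]21C | intermediate
13 | (5R,8S,9R,10S)-12-[(triethylsilyl)oxy]-6-[(triisopropylsilyl)oxy]-13,14,15,16-tetranorlabd-6-ene | CC[Si](CC)(CC)OCC[C@@H]1[C@H](C)C=C(O[Si](C(C)C)(C(C)C)C(C)C)[C@@H]2C(C)(C)CCC[C@]21C | intermediate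
14 | (5R,9R,10S)-12-[(triethylsilyl)oxy]-13,14,15,16-tetranorlabd-7-en-6-one | CC[Si](CC)(CC)OCC[C@@H]1C(C)=CC(=O)[C@@H]2C(C)(C)CCC[C@]21C | intermediate
15 | (5R,7R,8R,9S,10S)-7,8-epoxy-12-[(triethylsilyl)oxy]-13,14,15,16-tetranorlabdan-6-one (epoxide anti to C20) | CC[Si](CC)(CC)OCC[C@@H]1[C@@]3(C)O[C@H]3C(=O)[C@@H]2C(C)(C)CCC[C@]21C | intermediate
16 | hydrazone of 15 at C6 | CC[Si](CC)(CC)OCC[C@@H]1[C@@]3(C)O[C@H]3C(=NN)[C@@H]2C(C)(C)CCC[C@]21C | intermediate (not isolated)
17 | (5R,8S,9S,10R)-12-[(triethylsilyl)oxy]-13,14,15,16-tetranorlabd-6-en-8-ol (8-OH anti to C20) | CC[Si](CC)(CC)OCC[C@@H]1[C@@](C)(O)C=C[C@@H]2C(C)(C)CCC[C@]21C | intermediate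
18 | (5R,8S,9S,10R)-8,12-bis[(triethylsilyl)oxy]-13,14,15,16-tetranorlabd-6-ene | CC[Si](CC)(CC)OCC[C@@H]1[C@@](C)(O[Si](CC)(CC)CC)C=C[C@@H]2C(C)(C)CCC[C@]21C | intermediate
19 | (5R,6S,7S,8R,9S,10R)-8,12-bis[(triethylsilyl)oxy]-13,14,15,16-tetranorlabdane-6,7-diol (both hydroxyls anti to C20) | CC[Si](CC)(CC)OCC[C@@H]1[C@@](C)(O[Si](CC)(CC)CC)[C@@H](O)[C@@H](O)[C@@H]2C(C)(C)CCC[C@]21C | intermediate
20 | 6,7-O-dibutylstannylene acetal of 19 | CC[Si](CC)(CC)OCC[C@@H]1[C@@](C)(O[Si](CC)(CC)CC)[C@H]3O[Sn](CCCC)(CCCC)O[C@H]3[C@@H]2C(C)(C)CCC[C@]21C | intermediate (not isolated)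
21 | (5R,6S,8R,9S,10R)-6-hydroxy-8,12-bis[(triethylsilyl)oxy]-13,14,15,16-tetranorlabdan-7-one | CC[Si](CC)(CC)OCC[C@@H]1[C@@](C)(O[Si](CC)(CC)CC)C(=O)[C@@H](O)[C@@H]2C(C)(C)CCC[C@]21C | intermediate
22 | (5R,6S,7R,8R,9S,10R)-8,12-bis[(triethylsilyl)oxy]-13,14,15,16-tetranorlabdane-6,7-diol (6-OH anti, 7-OH syn to C20) | CC[Si](CC)(CC)OCC[C@@H]1[C@@](C)(O[Si](CC)(CC)CC)[C@H](O)[C@@H](O)[C@@H]2C(C)(C)CCC[C@]21C | intermediate
23 | (5R,6S,7R,8R,9S,10R)-8,12-bis[(triethylsilyl)oxy]-13,14,15,16-tetranorlabdane-6,7-diyl diacetate | CC[Si](CC)(CC)OCC[C@@H]1[C@@](C)(O[Si](CC)(CC)CC)[C@H](OC(C)=O)[C@@H](OC(C)=O)[C@@H]2C(C)(C)CCC[C@]21C | intermediate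
24 | alkoxydimethylsulfonium chloride formed from 23 at O12 | C[S+](C)OCC[C@@H]1[C@@](C)(O[Si](CC)(CC)CC)[C@H](OC(C)=O)[C@@H](OC(C)=O)[C@@H]2C(C)(C)CCC[C@]21C.[Cl-] | intermediate (not isolated)
25 | (5R,6S,7R,8R,9S,10R)-12-oxo-8-[(triethylsilyl)oxy]-13,14,15,16-tetranorlabdane-6,7-diyl diacetate | O=CC[C@@H]1[C@@](C)(O[Si](CC)(CC)CC)[C@H](OC(C)=O)[C@@H](OC(C)=O)[C@@H]2C(C)(C)CCC[C@]21C | intermediate
26 | (5R,6S,7R,8R,9S,10R,12Z)-13-iodo-8-[(triethylsilyl)oxy]-14,15-dinorlabd-12-ene-6,7-diyl diacetate | I/C(C)=C\C[C@@H]1[C@@](C)(O[Si](CC)(CC)CC)[C@H](OC(C)=O)[C@@H](OC(C)=O)[C@@H]2C(C)(C)CCC[C@]21C | intermediate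
27 | (5R,6S,7R,8R,9S,10R,12Z)-8-[(triethylsilyl)oxy]labda-12,14-diene-6,7-diyl diacetate | C=C/C(C)=C\C[C@@H]1[C@@](C)(O[Si](CC)(CC)CC)[C@H](OC(C)=O)[C@@H](OC(C)=O)[C@@H]2C(C)(C)CCC[C@]21C | intermediate
28 | (5R,6S,7R,8R,9S,10R,12Z)-8-hydroxylabda-12,14-diene-6,7-diyl diacetate (CNP0537572.1) | C=C/C(C)=C\C[C@@H]1[C@@](C)(O)[C@H](OC(C)=O)[C@@H](OC(C)=O)[C@@H]2C(C)(C)CCC[C@]21C | target

**Step count**
Total: 22 steps. Longest linear sequence: 21 steps (3 → 28, steps 2 to 22); step 1 is a one-step side branch.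

**Steps most likely to fail**

Step 7 (intramolecular Diels–Alder reaction). What may go wrong: the β,β-disubstituted enal may bind the boron catalyst weakly or turn over slowly, so that enantiofacial control is lost to a background reaction, or the dienol ether may be protodesilylated by the acidic catalyst before it cyclises. Fallback with known chemistry, setting out from 8: the cyclisation is promoted by the achiral Lewis acid Me2AlCl (CH2Cl2, −78 → −20 °C), the long-established Lewis-acid-promoted intramolecular Diels–Alder reaction of trienals. This should give the same trans-fused adduct as a racemate, that is 9 together with its mirror image, the (5S,8S,9S,10S)-aldehyde F1. The two are separated by preparative chromatography on a chiral stationary phase (cellulose tris(3,5-dimethylphenylcarbamate), hexane/i-PrOH) and the route is re-entered at 9. Absolute configuration then comes from resolution instead of catalysis.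

Step 13 (Wharton transposition). What may go wrong: hydrazone formation at the hindered C6 carbonyl may be slow, so that hydrazine opens the epoxide or the diazene decomposes along other paths. Fallback setting out from 15: reductive opening of the epoxy ketone at C7 with SmI2 (THF/MeOH, −78 °C) should give the 8-hydroxy-6-ketone F2. Silylation (Et3SiOTf, 2,6-lutidine, CH2Cl2) gives the bis(triethylsilyl) ether F3. Kinetic enolisation toward C7 and triflation (KN(SiMe3)2, PhNTf2, THF, −78 °C) gives the C6 enol triflate F4. Palladium-catalysed formate reduction (Pd(OAc)2, PPh3, Bu3N, HCO2H, DMF, 60 °C) then gives alkene 18, where the route is rejoined. The C8–O bond is again never broken.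

Step 16 (stannylene-mediated oxidation). What may go wrong: oxidation at the wrong hydroxyl, or over-oxidation with cleavage of the diol. Fallback setting out from 19: acetylation of the less hindered equatorial C6 hydroxyl (Ac2O, 1.1 equiv, pyridine, −20 °C) should give the 6-monoacetate F5. Dess–Martin oxidation of the remaining axial C7 hydroxyl gives the 6-acetoxy-7-ketone F6. Reduction with NaBH4 (EtOH, −20 °C) from the face anti to C20 gives the 7-hydroxy 6-acetate F7. Acetylation (Ac2O, 4-(dimethylamino)pyridine) then returns to the route at 23.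

**Further compounds**
F1 | step 7 | (5S,8S,9S,10S)-6-[(triisopropylsilyl)oxy]-12,13,14,15,16-pentanorlabd-6-en-11-al (mirror image of 9) | O=C[C@H]1[C@@H](C)C=C(O[Si](C(C)C)(C(C)C)C(C)C)[C@H]2C(C)(C)CCC[C@@]21C
F2 | step 13 | 8-hydroxy-12-[(triethylsilyl)oxy]-13,14,15,16-tetranorlabdan-6-one (8-OH anti to C20) | CC[Si](CC)(CC)OCC[C@@H]1[C@@](C)(O)CC(=O)[C@@H]2C(C)(C)CCC[C@]21C
F3 | step 13 | 8,12-bis[(triethylsilyl)oxy]-13,14,15,16-tetranorlabdan-6-one | CC[Si](CC)(CC)OCC[C@@H]1[C@@](C)(O[Si](CC)(CC)CC)CC(=O)[C@@H]2C(C)(C)CCC[C@]21C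
F4 | step 13 | 8,12-bis[(triethylsilyl)oxy]-13,14,15,16-tetranorlabd-6-en-6-yl trifluoromethanesulfonate | CC[Si](CC)(CC)OCC[C@@H]1[C@@](C)(O[Si](CC)(CC)CC)C=C(OS(=O)(=O)C(F)(F)F)[C@@H]2C(C)(C)CCC[C@]21C
F5 | step 16 | 6-monoacetate of 19 (7-OH axial, anti to C20) | CC[Si](CC)(CC)OCC[C@@H]1[C@@](C)(O[Si](CC)(CC)CC)[C@@H](O)[C@@H](OC(C)=O)[C@@H]2C(C)(C)CCC[C@]21C
F6 | step 16 | 6-acetoxy-8,12-bis[(triethylsilyl)oxy]-13,14,15,16-tetranorlabdan-7-one | CC[Si](CC)(CC)OCC[C@@H]1[C@@](C)(O[Si](CC)(CC)CC)C(=O)[C@@H](OC(C)=O)[C@@H]2C(C)(C)CCC[C@]21C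
F7 | step 16 | 6-monoacetate of 22 (7-OH equatorial, syn to C20) | CC[Si](CC)(CC)OCC[C@@H]1[C@@](C)(O[Si](CC)(CC)CC)[C@H](O)[C@@H](OC(C)=O)[C@@H]2C(C)(C)CCC[C@]21C
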